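The earlier runs and the new flask are calculated for an exercise.

Early on, at 40.0 min, the violet run holds 7.4 % of target, while the ochre run holds 14.9 % at the same moment. That is twice as much with twice the free catalyst, so the early rate follows free catalyst.

in all of them: starting material 0.40 M

|  | second substrate | capture agent | free catalyst | remark | time |
|---|---|---|---|---|---|
| violet | 0.40 M | 0.020 M | 2 mM | the very flask that is asked about, followed so far |  |
| ochre | 0.40 M | 0.020 M | 4 mM | run made earlier |  |
| flask | 0.400 M | 0.0200 M | 2.0 mM |  | 15 h |

- violet (time / min: starting material / %, target / %): 6.00: 98.2, 1.1; 10.0: 97.8, 1.8; 15.0: 96.7, 3.9; 25.0: 94.7, 5.4; 40.0: 92.4, 7.4; 80.0: 87.6, 12.4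
- ochre (time / h: starting material / %, target / %): 0.667: 85.1, 14.9; 2.00: 68.8, 30.0; 4.00: 61.6, 39.0; 6.00: 58.3, 41.9; 8.00: 57.0, 42.7; 10.0: 57.2, 43.3

(scatter of a reading: 0.3 percentage points)

- conversion of starting material at 15 h
- amount of target at 15 h, in percent of the starting material charged



I take the settings in turn. Time: ochre reads 42.7 % of target at 8.00 h and 43.3 % at 10.0 h, so it has nearly stopped, and the asked 15 h is longer than that. I expect the extra hours to add little. Starting material: ochre stops with 57.2 % still there, so its running out is not what stops ochre, and both runs share its charge, so they cannot show what more of it does. Capture agent and second substrate: both runs share the same charges, so they cannot show what these do, but ochre's capture agent, 0.020 M, exceeds its 4 mM of free catalyst.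

Free catalyst is the setting in which the two runs differ. If making target and losing catalyst both run in proportion to catalyst, their ratio at equal amounts of everything else does not depend on how much catalyst was charged. Ochre's last reading gives 43.3 moles of target per mole of catalyst charged; this capacity, the turnover number, is what I carry. The ratio may drift as starting material falls, and the flask keeps more of it, so for this flask my 21.7 % of target, equal to the conversion because the readings balance, may come out slightly low.

The forecast gives 23 % for conversion and 23 % for target, each within 20 % to 26.5 %, holding that “the catalyst dies rather than the reaction reaching completion”, and my figure lies slightly lower. The flask gives 22.2 % conversion and 22.2 % target.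

    second substrate + free catalyst ⇌ catalyst intermediate B (K = 1.11 M⁻¹, k = 0.895 M⁻¹ s⁻¹)
    catalyst intermediate B → free catalyst + second product (k = 0.0183 s⁻¹)
    catalyst intermediate B + capture agent → trapped intermediate (k = 0.0483 M⁻¹ s⁻¹)
    catalyst intermediate A → free catalyst + target (k = 0.0198 s⁻¹)
    starting material + free catalyst ⇌ catalyst intermediate A (K = 2.45 M⁻¹, k = 1.69 M⁻¹ s⁻¹)

In this flask, target reaches 13.4 % at 1.50 h, when 60.0 % of the catalyst is already trapped intermediate. By 7.50 h, 98.8 % is trapped and target stands at 21.9 %, against 22.2 % at 150 h. The capacity here is 44.3, against 43.3 from ochre. With 0.0050 M of free catalyst, the capacity gives 54.1 % of target; that neighbour flask gives 53.3 %.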